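# Proposed total synthesis of CNP0202121.1 by carbonylative flavone annulation

## The problem

The target 24 is a biflavonoid: a 5-hydroxy-7-methoxyflavone and a (2S)-5,4'-dihydroxy-7-methoxyflavanone, joined by a diaryl ether from the flavone C4' oxygen to flavanone C6. That ether oxygen sits on a fully substituted carbon between the C5 hydroxyl and the C7 methoxy group, so it is best introduced while this ring is still a simple, symmetric phenol. Flavanone C2 is the only stereocentre, and nothing else in the molecule can control it, so a chiral catalyst must set it. C2 is also labile: base opens the dihydropyranone by retro-oxa-Michael reaction to the 2'-hydroxychalcone, and strong acid can ionise the benzylic C2–O1 bond with help from the 4'-oxygen. A temporary carbinol centre at flavanone C4, if one is introduced, is controlled by C2 but is erased again and needs no control. The two C5 hydroxyls are hydrogen-bonded to the neighbouring C4 carbonyls, which sets them apart from the C7 methyl ethers. Both benzo rings can therefore be carried as dimethyl ethers, made from symmetric dimethoxyphenols, and unveiled at the end by chelation-directed demethylation. The flavone is the robust half and the flavanone the fragile half, so the flavanone must be masked in any step that uses amines and heat. The key step rests on the flavone pyranone (O1, C2, C3, C4, C4a, C8a): C4 is a single carbonyl carbon between C4a, which lies ortho to the phenolic O1, and C3, and C2–C3 is a latent aryl alkyne. The ring can thus be assembled from an ortho-iodophenol, carbon monoxide 18 and a terminal aryl alkyne, and the iodophenol derives from symmetric 3,5-dimethoxyphenol 16.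

## Retrosynthesis

**24 to 23 (no skeletal bond cut).** The three free phenols of 24 are traced to the benzyl ether and the two peri methyl ethers of 23. Using methyl at both C5 and C7, and not two different groups, lets both benzo rings descend from symmetric dimethoxyphenols. The forward step must cleave only the ethers that chelate to a C4 carbonyl, plus the benzyl ether, and must leave the C7 methyl ethers, the diaryl ether and C2 alone.

**23 to 22 to 21 (oxidation level at flavanone C4).** The flavanone carbonyl of 23 is traced through alcohol 22 to the silyl ether 21. A flavanone would not survive the amine and heat of the ring-forming step, whereas a 4-silyloxyflavan has no carbonyl, no acidic C3 hydrogen and no free hydroxyl. The cost is one desilylation and one oxidation after the key step. The C4 centre is transient, so its configuration makes no demand.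

**21 to 15 + 17 + 18 (key disconnection).** The flavone pyranone is opened at C4a–C4, C4–C3 and O1–C2, giving iodophenol 17, carbon monoxide 18 and alkyne 15. The neighbouring cuts of a flavone (acyl transfer and cyclodehydration, or oxidative cyclisation of a chalcone) make one bond at a time, need a preformed acetophenone and end with acid or an oxidant. Here three bonds and the ring form in one operation, and the cut falls between two halves of comparable size at the last skeleton-forming step. Alkyne 15 already carries the stereocentre and the diaryl ether. The forward reaction must carbonylate before it alkynylates, close 6-endo and not 5-exo, and tolerate silyl and benzyl ethers.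

**17 to 16 (C–I bond).** The iodide is placed ortho to the hydroxyl of 16. Both ortho positions are equivalent, so the only question is ortho against para substitution.

**15 to 14 to 12 + 13 (aryl–alkyne bond).** The ethynyl group is cut at the aryl carbon, giving aryl bromide 12 and trimethylsilylacetylene 13 by way of silyl alkyne 14. The bromine is a latent alkyne that is inert to all the chemistry used to build the flavan. The forward coupling must activate an electron-rich aryl bromide.

**12 to 11 to 10 (protection and reduction).** Silyl ether 12 comes from alcohol 11, and 11 from flavanone 10 by hydride reduction. This is done before the amine-based coupling steps so that the (2S)-flavanone is never heated with base.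

**10 to 8 + 9 (C2–C1' bond).** The aryl group at C2 is cut away, giving achiral chromone 8 and 4-(benzyloxy)phenylboronic acid 9. The neighbouring cut, O1–C2 closure of a chalcone, has no reliable enantiocontrol without an extra activating group. Conjugate arylation sets the only permanent stereocentre by catalyst control at a planar carbon. The forward step needs facial selectivity at C2, non-basic conditions and tolerance of the C–Br bond.

**8 to 6 to 5 (pyranone carbon and acetyl group).** Chromone C2 is traced to a formamide acetal carbon condensed onto acetophenone 6 (through enaminone 7), and the acetyl group of 6 to a Friedel–Crafts acylation of phenol 5. Phenol 5 is symmetric, so the two positions ortho to its hydroxyl are identical and the acylation is regiochemically unambiguous.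

**5 to 3 to 1 + 2 (phenol oxygen and diaryl ether).** The hydroxyl of 5 is traced to the formyl group of aldehyde 3 by peracid oxidation (through formate 4). The diaryl ether of 3 is cut to syringaldehyde 1 and 4-bromophenylboronic acid 2. Syringaldehyde supplies the hindered oxygen flanked by two methoxy groups, its formyl group serves as a masked hydroxyl, and the ether is made on the cheapest and least crowded substrate of the route.

## Roads not taken

**Alternative 1:** The cut is the aryl ketone bond C4–C4a of the flavanone. In the forward direction the (S)-3-aryloxy-3-arylpropanoic acid A1, with the flavone already in place, is activated in situ as a mixed fluorinated anhydride. It then acylates the carbon ortho to the ether oxygen of its symmetric 3,5-dimethoxy-4-aryloxyphenyl ring and gives the 4'-O-acetyl flavanone A2.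
- Merits: C2 is set early by stoichiometrically reliable chemistry, symmetry fixes the regiochemistry, and no carbon monoxide under pressure is needed. The flavanone carbonyl is formed directly, so the four redox and protecting-group steps around flavanone C4 in the chosen plan would be saved. In step count this road is better.
- Weak points: the benzylic C–O bond of A1 lies β to an activated acyl group and carries a para-oxygenated aryl group. In a strongly acidic acylating medium it can ionise or eliminate to a cinnamate and a phenol, which would both racemise and fragment the molecule. The acetate on the 4'-oxygen only tempers this. The ether of A1 has to be made by substitution at an electron-rich benzylic carbinol, where partial loss of configuration is a known hazard. The nucleophilic benzo ring of the flavone, between two methoxy groups, competes for the acylium. The flavone must be built first, so the sequence is linear.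
- Comparison: the chosen plan is longer around C4, but its stereocentre is made under neutral catalytic conditions and meets a strong Lewis acid only in the last step, and the two halves are joined convergently.

**Alternative 2:** The cut is O1–C2 of the flavanone. In the forward direction the alkylidene β-ketoester A3, which carries a free ring phenol and a tert-butyl ester as temporary activator, cyclises by intramolecular oxa-Michael addition under a bifunctional cinchona thiourea. The product is the trans 3-tert-butoxycarbonyl (2S)-flavanone A4, and the ester is removed afterwards by acid-induced dealkylation and decarboxylation.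
- Merits: the ring closure itself sets C2, the catalyst is cheap and metal-free, and both enantiomers are available from the pseudo-enantiomeric alkaloids. In directness of stereocontrol it is at least the equal of the chosen plan.
- Weak points: the activating ester must be installed on a hindered, 2,6-dioxygenated aryl ketone and condensed with the aryl aldehyde. It must then be removed with acid and heat, under which a flavanone can equilibrate with its ring-opened form. Electron-rich substrates with a substituent ortho to the ketone tend to cyclise without the catalyst, and this background reaction is racemic. The key step joins no fragments, so the diaryl ether and the flavone have to be carried through a long linear sequence.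
- Comparison: the chosen plan needs a palladium catalyst and a chiral ligand for C2, but it arylates an achiral chromone that has no uncatalysed pathway, and it keeps the fragment union for the end.

**Alternative 3:** The cut removes the flavanone benzo ring at C4a–C5 and C8–C8a. In the forward direction the Brassard-type diene A5, a 2-aryloxy-1,3-dimethoxy-1-trimethylsilyloxybutadiene bearing the flavone, adds across the brominated double bond of the (S)-5-bromo-2-aryl-2,3-dihydropyran-4-one A6. Loss of hydrogen bromide and methanol aromatises the new ring to A7.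
- Merits: the crowded benzo ring is made with its three oxygens already differentiated, and the flavanone C5 hydroxyl emerges free, so only the flavone peri ether needs cleavage. In both respects this road is better than the chosen one.
- Weak points: A5 is a tetra-oxygenated silyl ketene acetal that is sensitive to hydrolysis. It must be generated by strong-base enolisation in the presence of the flavone carbonyl, and its 2-aryloxy group disfavours the reactive s-cis conformation. The stereocentre of A6 lies β to a vinylogous ester carbonyl and can be lost by ring opening on heating or during the elimination. Precedent for dienes with this substitution pattern is thin.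
- Comparison: the chosen plan cannot match the free C5 hydroxyl, but it uses only stable, known reagent classes, and it solves the hindered ether at the outset by symmetry.

Key step: step 11

## Route

Remark: the flavan-4-ol intermediates 11, 12, 14, 15 and 19–22 are written as the 2,4-cis (2S,4S) epimers expected from hydride reduction. C4 returns to a carbonyl in step 13, so any trans epimer would be carried through without consequence.

Step 1
Reactants: 1 syringaldehyde (4-hydroxy-3,5-dimethoxybenzaldehyde); 2 4-bromophenylboronic acid
Product: 3 4-(4-bromophenoxy)-3,5-dimethoxybenzaldehyde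
Conditions: Cu(OAc)2 (1 equiv), pyridine, 4 Å MS, CH2Cl2, O2 (1 atm), rt
Reagents that add atoms: none
Why: Chan–Lam O-arylation of a phenol with an arylboronic acid; it runs at room temperature, tolerates the aldehyde and leaves the C–Br bond untouched. Di-ortho-substituted phenols are known substrates but react slowly, so 2 is used in excess.

Step 2
Reactants: 3 4-(4-bromophenoxy)-3,5-dimethoxybenzaldehyde
Product: 5 4-(4-bromophenoxy)-3,5-dimethoxyphenol, via aryl formate 4 (not isolated)
Conditions: mCPBA, CH2Cl2, rt; then K2CO3, MeOH, rt
Reagents that add atoms: 3-chloroperoxybenzoic acid (mCPBA), O=C(OO)c1cccc(Cl)c1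
Why: Baeyer–Villiger (Dakin-type) oxidation; in the Criegee adduct the oxygen-rich aryl group migrates in preference to hydrogen, as with other trioxygenated benzaldehydes. The formate 4 is methanolysed in the same flask.

Step 3
Reactants: 5 4-(4-bromophenoxy)-3,5-dimethoxyphenol
Product: 6 1-[3-(4-bromophenoxy)-6-hydroxy-2,4-dimethoxyphenyl]ethan-1-one
Conditions: AcOH, BF3·OEt2, 90 °C; aq. NaOAc work-up
Reagents that add atoms: acetic acid, CC(=O)O
Why: BF3-promoted Friedel–Crafts acetylation (O-acylation and Fries-type transfer); the two positions ortho to the hydroxyl are equivalent and each is para to a methoxy group. The bromophenoxy ring is far less nucleophilic, and boron chelation of the product prevents a second acylation.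

Step 4
Reactants: 6 1-[3-(4-bromophenoxy)-6-hydroxy-2,4-dimethoxyphenyl]ethan-1-one
Product: 8 6-(4-bromophenoxy)-5,7-dimethoxy-4H-chromen-4-one, via dimethylamino enone 7 (not isolated)
Conditions: Me2NCH(OMe)2, toluene, 100 °C; then conc. HCl, CH2Cl2, 40 °C
Reagents that add atoms: N,N-dimethylformamide dimethyl acetal, COC(OC)N(C)C
Why: Standard chromone annulation of a 2-hydroxyacetophenone; condensation gives enaminone 7, and acid then triggers conjugate addition of the phenol and loss of dimethylamine.

Step 5
Reactants: 8 6-(4-bromophenoxy)-5,7-dimethoxy-4H-chromen-4-one; 9 4-(benzyloxy)phenylboronic acid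
Product: 10 (2S)-2-[4-(benzyloxy)phenyl]-6-(4-bromophenoxy)-5,7-dimethoxychroman-4-one
Conditions: Pd(OCOCF3)2 (5 mol%), (R)-t-BuPyOx (6 mol%), NH4PF6, H2O, ClCH2CH2Cl, 60 °C
Reagents that add atoms: none
Why: Catalytic asymmetric conjugate addition of an arylboronic acid to a chromone by a cationic divalent palladium–pyridinooxazoline complex (transmetalation, enone insertion, protonolysis). The tert-butyl group of (R)-4-tert-butyl-2-(pyridin-2-yl)-4,5-dihydrooxazole should direct the aryl group to the Re face of C2 and so give (2S), by analogy with the sense this ligand class shows with cyclic enones; if the sense on this substrate proves opposite, the antipodal ligand is used. The medium is not basic, so the flavanone should not ring-open, and divalent palladium does not insert into the C–Br bond.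

Step 6
Reactants: 10 (2S)-2-[4-(benzyloxy)phenyl]-6-(4-bromophenoxy)-5,7-dimethoxychroman-4-one
Product: 11 (2S,4S)-2-[4-(benzyloxy)phenyl]-6-(4-bromophenoxy)-5,7-dimethoxychroman-4-ol (2,4-cis)
Conditions: NaBH4, MeOH–THF, 0 °C
Reagents that add atoms: none
Why: Borohydride reduction of a flavanone; with the 2-aryl group equatorial, hydride should add to give the 2,4-cis carbinol under substrate control by C2. The C4 configuration is not needed later, and the cold, brief reaction should not open the ring.

Step 7
Reactants: 11 (2S,4S)-2-[4-(benzyloxy)phenyl]-6-(4-bromophenoxy)-5,7-dimethoxychroman-4-ol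
Product: 12 (2S,4S)-2-[4-(benzyloxy)phenyl]-6-(4-bromophenoxy)-4-[(tert-butyldimethylsilyl)oxy]-5,7-dimethoxychroman
Conditions: TBSCl, imidazole, DMF, rt to 40 °C
Reagents that add atoms: tert-butyldimethylsilyl chloride, CC(C)(C)[Si](C)(C)Cl
Why: Silylation of a secondary alcohol under basic conditions, which avoid ionisation of the electron-rich benzylic carbinol. The silyl ether removes the hydroxyl that would otherwise capture an aroyl–palladium species in step 11.

Step 8
Reactants: 12 (2S,4S)-2-[4-(benzyloxy)phenyl]-6-(4-bromophenoxy)-4-[(tert-butyldimethylsilyl)oxy]-5,7-dimethoxychroman; 13 trimethylsilylacetylene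
Product: 14 (2S,4S)-2-[4-(benzyloxy)phenyl]-4-[(tert-butyldimethylsilyl)oxy]-5,7-dimethoxy-6-{4-[(trimethylsilyl)ethynyl]phenoxy}chroman
Conditions: PdCl2(PhCN)2, P(t-Bu)3, CuI, i-Pr2NH, dioxane, rt
Reagents that add atoms: none
Why: Sonogashira coupling; the bulky, electron-rich phosphine allows zerovalent palladium to insert into an electron-rich aryl bromide at room temperature. Ethers and silyl ethers are inert under these conditions.

Step 9
Reactants: 14 (2S,4S)-2-[4-(benzyloxy)phenyl]-4-[(tert-butyldimethylsilyl)oxy]-5,7-dimethoxy-6-{4-[(trimethylsilyl)ethynyl]phenoxy}chroman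
Product: 15 (2S,4S)-2-[4-(benzyloxy)phenyl]-4-[(tert-butyldimethylsilyl)oxy]-6-(4-ethynylphenoxy)-5,7-dimethoxychroman
Conditions: K2CO3, MeOH–THF, rt
Reagents that add atoms: none
Why: Methanolysis of the alkynyl C–Si bond with catalytic carbonate; the secondary tert-butyldimethylsilyl ether is stable to these conditions.

Step 10
Reactants: 16 3,5-dimethoxyphenol
Product: 17 2-iodo-3,5-dimethoxyphenol
Conditions: NIS, CH2Cl2, 0 °C
Reagents that add atoms: N-iodosuccinimide, O=C1CCC(=O)N1I
Why: Electrophilic aromatic iodination; the two equivalent positions ortho to the hydroxyl are less hindered than the position between the two methoxy groups. Any 4-iodo isomer would be removed by chromatography.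

Step 11
Reactants: 15 (2S,4S)-2-[4-(benzyloxy)phenyl]-4-[(tert-butyldimethylsilyl)oxy]-6-(4-ethynylphenoxy)-5,7-dimethoxychroman; 17 2-iodo-3,5-dimethoxyphenol; 18 carbon monoxide
Product: 21 2-[4-({(2S,4S)-2-[4-(benzyloxy)phenyl]-4-[(tert-butyldimethylsilyl)oxy]-5,7-dimethoxychroman-6-yl}oxy)phenyl]-5,7-dimethoxy-4H-chromen-4-one, via hydroxyaryl ynone 19 (not isolated), via diethylamino enone 20 (not isolated)
Conditions: PdCl2(PPh3)2 (5 mol%), CO (20 bar), Et2NH, 120 °C
Reagents that add atoms: none
Why: Zerovalent palladium, formed in the flask from PdCl2(PPh3)2, inserts into the C–I bond of 17; CO insertion gives an aroyl–palladium iodide, the amine-deprotonated alkyne 15 displaces iodide, and reductive elimination releases ynone 19 (bonds C4a–C4 and C4–C3). Diethylamine adds to the ynone to give enaminone 20, and the ortho hydroxyl then attacks the amine-bearing carbon and expels diethylamine, forming O1–C2. The closest known reaction type is the carbonylative annulation of ortho-iodophenols with terminal aryl alkynes to flavones under PdCl2(PPh3)2 in a secondary amine. The one ring formed, the pyranone, closes in the 6-endo mode (6-endo-trig addition–elimination on 20, net 6-endo-dig with respect to 19). No stereocentre is created, and C2 and C4 of the flavan are remote and not epimerisable under basic conditions. Three selectivities are needed: carbonylation ahead of direct alkynylation, which CO pressure and the electron-rich aryl–palladium favour; capture of the aroyl–palladium by the alkyne and not by the amine, for which 17 is used in excess so that 15 stays limiting; and flavone over aurone, which the enaminone pathway secures by removing the 5-exo attack on the ynone. In the substrate the flavanone is present as a silyl-protected flavan-4-ol with no carbonyl, no acidic hydrogen and no free hydroxyl, so the amine cannot open it and no alcohol competes for the aroyl–palladium.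

Step 12
Reactants: 21 2-[4-({(2S,4S)-2-[4-(benzyloxy)phenyl]-4-[(tert-butyldimethylsilyl)oxy]-5,7-dimethoxychroman-6-yl}oxy)phenyl]-5,7-dimethoxy-4H-chromen-4-one
Product: 22 2-[4-({(2S,4S)-2-[4-(benzyloxy)phenyl]-4-hydroxy-5,7-dimethoxychroman-6-yl}oxy)phenyl]-5,7-dimethoxy-4H-chromen-4-one
Conditions: TBAF, THF, rt
Reagents that add atoms: none
Why: Fluoride-induced cleavage of a silyl ether; the flavone, the benzyl ether and the methyl ethers are inert. The acid-sensitive benzylic alcohol 22 would be used crude in the next step.

Step 13
Reactants: 22 2-[4-({(2S,4S)-2-[4-(benzyloxy)phenyl]-4-hydroxy-5,7-dimethoxychroman-6-yl}oxy)phenyl]-5,7-dimethoxy-4H-chromen-4-one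
Product: 23 (2S)-2-[4-(benzyloxy)phenyl]-6-[4-(5,7-dimethoxy-4-oxo-4H-chromen-2-yl)phenoxy]-5,7-dimethoxychroman-4-one
Conditions: Dess–Martin periodinane, pyridine, CH2Cl2, rt
Reagents that add atoms: none
Why: Dess–Martin oxidation of a secondary benzylic alcohol to the aryl ketone under buffered, near-neutral conditions. This removes the C4 stereocentre and does not touch C2.

Step 14
Reactants: 23 (2S)-2-[4-(benzyloxy)phenyl]-6-[4-(5,7-dimethoxy-4-oxo-4H-chromen-2-yl)phenoxy]-5,7-dimethoxychroman-4-one
Product: 24 (2S)-5-hydroxy-6-[4-(5-hydroxy-7-methoxy-4-oxo-4H-chromen-2-yl)phenoxy]-2-(4-hydroxyphenyl)-7-methoxychroman-4-one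
Conditions: BCl3, C6HMe5, CH2Cl2, −78 to 0 °C; then H2O
Reagents that add atoms: none
Why: Chelation-directed Lewis-acid dealkylation; BCl3 bound to each C4 carbonyl cleaves only the peri (C5) methyl ether of each unit. The benzyl ether is cleaved at low temperature with pentamethylbenzene as cation scavenger, and the non-chelated C7 methyl ethers and the diaryl ether should remain.

## Compound list

1 | syringaldehyde (4-hydroxy-3,5-dimethoxybenzaldehyde) | COc1cc(C=O)cc(OC)c1O | starting material
2 | 4-bromophenylboronic acid | OB(O)c1ccc(Br)cc1 | starting material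
3 | 4-(4-bromophenoxy)-3,5-dimethoxybenzaldehyde | COc1cc(C=O)cc(OC)c1Oc1ccc(Br)cc1 | intermediate
4 | 4-(4-bromophenoxy)-3,5-dimethoxyphenyl formate (formed in the flask) | COc1cc(OC=O)cc(OC)c1Oc1ccc(Br)cc1 | intermediate
5 | 4-(4-bromophenoxy)-3,5-dimethoxyphenol | COc1cc(O)cc(OC)c1Oc1ccc(Br)cc1 | intermediate
6 | 1-[3-(4-bromophenoxy)-6-hydroxy-2,4-dimethoxyphenyl]ethan-1-one | CC(=O)c1c(O)cc(OC)c(Oc2ccc(Br)cc2)c1OC | intermediate
7 | (E)-1-[3-(4-bromophenoxy)-6-hydroxy-2,4-dimethoxyphenyl]-3-(dimethylamino)prop-2-en-1-one (formed in the flask) | CN(C)/C=C/C(=O)c1c(O)cc(OC)c(Oc2ccc(Br)cc2)c1OC | intermediate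
8 | 6-(4-bromophenoxy)-5,7-dimethoxy-4H-chromen-4-one | COc1cc2occc(=O)c2c(OC)c1Oc1ccc(Br)cc1 | intermediate
9 | 4-(benzyloxy)phenylboronic acid | OB(O)c1ccc(OCc2ccccc2)cc1 | starting material
10 | (2S)-2-[4-(benzyloxy)phenyl]-6-(4-bromophenoxy)-5,7-dimethoxychroman-4-one | COc1cc2c(c(OC)c1Oc1ccc(Br)cc1)C(=O)C[C@@H](c1ccc(OCc3ccccc3)cc1)O2 | intermediate
11 | (2S,4S)-2-[4-(benzyloxy)phenyl]-6-(4-bromophenoxy)-5,7-dimethoxychroman-4-ol (2,4-cis) | COc1cc2c(c(OC)c1Oc1ccc(Br)cc1)[C@@H](O)C[C@@H](c1ccc(OCc3ccccc3)cc1)O2 | intermediate
12 | (2S,4S)-2-[4-(benzyloxy)phenyl]-6-(4-bromophenoxy)-4-[(tert-butyldimethylsilyl)oxy]-5,7-dimethoxychroman | COc1cc2c(c(OC)c1Oc1ccc(Br)cc1)[C@@H](O[Si](C)(C)C(C)(C)C)C[C@@H](c1ccc(OCc3ccccc3)cc1)O2 | intermediate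
13 | trimethylsilylacetylene | C#C[Si](C)(C)C | starting material
14 | (2S,4S)-2-[4-(benzyloxy)phenyl]-4-[(tert-butyldimethylsilyl)oxy]-5,7-dimethoxy-6-{4-[(trimethylsilyl)ethynyl]phenoxy}chroman | COc1cc2c(c(OC)c1Oc1ccc(C#C[Si](C)(C)C)cc1)[C@@H](O[Si](C)(C)C(C)(C)C)C[C@@H](c1ccc(OCc3ccccc3)cc1)O2 | intermediate
15 | (2S,4S)-2-[4-(benzyloxy)phenyl]-4-[(tert-butyldimethylsilyl)oxy]-6-(4-ethynylphenoxy)-5,7-dimethoxychroman | C#Cc1ccc(Oc2c(OC)cc3c(c2OC)[C@@H](O[Si](C)(C)C(C)(C)C)C[C@@H](c2ccc(OCc4ccccc4)cc2)O3)cc1 | intermediate
16 | 3,5-dimethoxyphenol | COc1cc(O)cc(OC)c1 | starting material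
17 | 2-iodo-3,5-dimethoxyphenol | COc1cc(O)c(I)c(OC)c1 | intermediate
18 | carbon monoxide | [C-]#[O+] | starting material
19 | 3-[4-({(2S,4S)-2-[4-(benzyloxy)phenyl]-4-[(tert-butyldimethylsilyl)oxy]-5,7-dimethoxychroman-6-yl}oxy)phenyl]-1-(2-hydroxy-4,6-dimethoxyphenyl)prop-2-yn-1-one (formed in the flask) | COc1cc(O)c(C(=O)C#Cc2ccc(Oc3c(OC)cc4c(c3OC)[C@@H](O[Si](C)(C)C(C)(C)C)C[C@@H](c3ccc(OCc5ccccc5)cc3)O4)cc2)c(OC)c1 | intermediate
20 | (E)-3-(diethylamino)-3-[4-({(2S,4S)-2-[4-(benzyloxy)phenyl]-4-[(tert-butyldimethylsilyl)oxy]-5,7-dimethoxychroman-6-yl}oxy)phenyl]-1-(2-hydroxy-4,6-dimethoxyphenyl)prop-2-en-1-one (formed in the flask) | CCN(CC)/C(c1ccc(Oc2c(OC)cc3c(c2OC)[C@@H](O[Si](C)(C)C(C)(C)C)C[C@@H](c2ccc(OCc4ccccc4)cc2)O3)cc1)=C/C(=O)c1c(O)cc(OC)cc1OC | intermediate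
21 | 2-[4-({(2S,4S)-2-[4-(benzyloxy)phenyl]-4-[(tert-butyldimethylsilyl)oxy]-5,7-dimethoxychroman-6-yl}oxy)phenyl]-5,7-dimethoxy-4H-chromen-4-one | COc1cc(OC)c2c(=O)cc(-c3ccc(Oc4c(OC)cc5c(c4OC)[C@@H](O[Si](C)(C)C(C)(C)C)C[C@@H](c4ccc(OCc6ccccc6)cc4)O5)cc3)oc2c1 | intermediate
22 | 2-[4-({(2S,4S)-2-[4-(benzyloxy)phenyl]-4-hydroxy-5,7-dimethoxychroman-6-yl}oxy)phenyl]-5,7-dimethoxy-4H-chromen-4-one | COc1cc(OC)c2c(=O)cc(-c3ccc(Oc4c(OC)cc5c(c4OC)[C@@H](O)C[C@@H](c4ccc(OCc6ccccc6)cc4)O5)cc3)oc2c1 | intermediate
23 | (2S)-2-[4-(benzyloxy)phenyl]-6-[4-(5,7-dimethoxy-4-oxo-4H-chromen-2-yl)phenoxy]-5,7-dimethoxychroman-4-one | COc1cc(OC)c2c(=O)cc(-c3ccc(Oc4c(OC)cc5c(c4OC)C(=O)C[C@@H](c4ccc(OCc6ccccc6)cc4)O5)cc3)oc2c1 | intermediate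
24 | (2S)-5-hydroxy-6-[4-(5-hydroxy-7-methoxy-4-oxo-4H-chromen-2-yl)phenoxy]-2-(4-hydroxyphenyl)-7-methoxychroman-4-one (CNP0202121.1) | COc1cc(O)c2c(=O)cc(-c3ccc(Oc4c(OC)cc5c(c4O)C(=O)C[C@@H](c4ccc(O)cc4)O5)cc3)oc2c1 | target

## Step count and least certain steps

Total steps: 14. Longest linear sequence: 13 (steps 1–9 and 11–14); step 10 is a one-step branch.

**Step 11 (key step).** The most likely failure is coupling of the aryl–palladium with the alkyne before CO insertion, which leads to a 2-alkynylphenol and on to a benzofuran. A second is capture of the aroyl–palladium by diethylamine (aminocarbonylation). Both become competitive because the iodide is electron-rich and flanked by a hydroxyl and a methoxy group, so oxidative addition is slow and the catalyst must survive at 120 °C.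

The fallback avoids carbon monoxide, sets out from 15 and returns at 21.
- Commercial 2-hydroxy-4,6-dimethoxybenzoic acid is acetylated (Ac2O, pyridine) to 2-acetoxy-4,6-dimethoxybenzoic acid F1.
- Oxalyl chloride with catalytic DMF converts this into 2-acetoxy-4,6-dimethoxybenzoyl chloride F2.
- Acyl Sonogashira coupling of F2 with 15 (PdCl2(PPh3)2, CuI, Et3N, THF, rt) gives 2-{3-[4-({(2S,4S)-2-[4-(benzyloxy)phenyl]-4-[(tert-butyldimethylsilyl)oxy]-5,7-dimethoxychroman-6-yl}oxy)phenyl]prop-2-ynoyl}-3,5-dimethoxyphenyl acetate F3.
- Diethylamine in ethanol then adds to the ynone, removes the acetate by aminolysis and closes the pyranone through the same enaminone pathway to give 21.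

**Step 5.** The most likely failure is slow insertion of the electron-rich, peri-substituted chromone into the aryl–palladium bond, so that protodeboronation and homocoupling of 9 dominate. Incomplete facial discrimination on this trioxygenated substrate is also possible.

The fallback sets out from 6 and returns at 11, bypassing steps 4–6.
- Claisen–Schmidt condensation of 6 with 4-(benzyloxy)benzaldehyde (KOH, EtOH) gives (E)-3-[4-(benzyloxy)phenyl]-1-[3-(4-bromophenoxy)-6-hydroxy-2,4-dimethoxyphenyl]prop-2-en-1-one F4.
- NaOAc in refluxing ethanol cyclises this to racemic 2-[4-(benzyloxy)phenyl]-6-(4-bromophenoxy)-5,7-dimethoxychroman-4-one F5.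
- Kinetic resolution by asymmetric transfer hydrogenation (RuCl(p-cymene)[(S,S)-TsDPEN], HCO2H/Et3N; the catalyst antipode that sets C4 as S) reduces the (2S) enantiomer to the cis alcohol 11.
- The unreacted (2R)-2-[4-(benzyloxy)phenyl]-6-(4-bromophenoxy)-5,7-dimethoxychroman-4-one F6 is separated and can be racemised with base for recycling.

**Step 14.** The most likely failure is erosion of configuration at C2 by Lewis-acid-promoted opening of the dihydropyranone once the C5 hydroxyl is free. Incomplete cleavage of the hindered flavanone C5 methyl ether next to the aryloxy group is the other risk.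

The fallback separates the two events, sets out from 23 and returns at 24.
- Hydrogenolysis (H2, Pd/C, EtOAc) removes the benzyl group and gives (2S)-6-[4-(5,7-dimethoxy-4-oxo-4H-chromen-2-yl)phenoxy]-2-(4-hydroxyphenyl)-5,7-dimethoxychroman-4-one F7.
- The two peri methyl ethers are then cleaved under milder chelation control with MgI2·OEt2 in warm toluene–ether to give 24.

**Step 1.** The most likely failure is slow coupling at copper of the doubly ortho-substituted, electron-poor phenoxide, so that 2 is consumed by protodeboronation and oxidative homocoupling. The fallback sets out from 1 and returns at 3: an Ullmann-type etherification with 1-bromo-4-iodobenzene (CuI, picolinic acid, K3PO4, DMSO, 90 °C). It relies on selective reaction of the C–I bond and makes no new intermediate.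

## Further compounds

F1 | step 11 | 2-acetoxy-4,6-dimethoxybenzoic acid | CC(=O)Oc1cc(OC)cc(OC)c1C(=O)O
F2 | step 11 | 2-acetoxy-4,6-dimethoxybenzoyl chloride | CC(=O)Oc1cc(OC)cc(OC)c1C(=O)Cl
F3 | step 11 | 2-{3-[4-({(2S,4S)-2-[4-(benzyloxy)phenyl]-4-[(tert-butyldimethylsilyl)oxy]-5,7-dimethoxychroman-6-yl}oxy)phenyl]prop-2-ynoyl}-3,5-dimethoxyphenyl acetate | CC(=O)Oc1cc(OC)cc(OC)c1C(=O)C#Cc1ccc(Oc2c(OC)cc3c(c2OC)[C@@H](O[Si](C)(C)C(C)(C)C)C[C@@H](c2ccc(OCc4ccccc4)cc2)O3)cc1
F4 | step 5 | (E)-3-[4-(benzyloxy)phenyl]-1-[3-(4-bromophenoxy)-6-hydroxy-2,4-dimethoxyphenyl]prop-2-en-1-one | COc1cc(O)c(C(=O)/C=C/c2ccc(OCc3ccccc3)cc2)c(OC)c1Oc1ccc(Br)cc1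
F5 | step 5 | racemic 2-[4-(benzyloxy)phenyl]-6-(4-bromophenoxy)-5,7-dimethoxychroman-4-one | COc1cc2c(c(OC)c1Oc1ccc(Br)cc1)C(=O)CC(c1ccc(OCc3ccccc3)cc1)O2
F6 | step 5 | (2R)-2-[4-(benzyloxy)phenyl]-6-(4-bromophenoxy)-5,7-dimethoxychroman-4-one | COc1cc2c(c(OC)c1Oc1ccc(Br)cc1)C(=O)C[C@H](c1ccc(OCc3ccccc3)cc1)O2
F7 | step 14 | (2S)-6-[4-(5,7-dimethoxy-4-oxo-4H-chromen-2-yl)phenoxy]-2-(4-hydroxyphenyl)-5,7-dimethoxychroman-4-one | COc1cc(OC)c2c(=O)cc(-c3ccc(Oc4c(OC)cc5c(c4OC)C(=O)C[C@@H](c4ccc(O)cc4)O5)cc3)oc2c1
F0 | step 1 | none | none
A1 | alternative 1 | (3S)-3-[4-(acetyloxy)phenyl]-3-{4-[4-(5,7-dimethoxy-4-oxo-4H-chromen-2-yl)phenoxy]-3,5-dimethoxyphenoxy}propanoic acid | COc1cc(OC)c2c(=O)cc(-c3ccc(Oc4c(OC)cc(O[C@@H](CC(=O)O)c5ccc(OC(C)=O)cc5)cc4OC)cc3)oc2c1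
A2 | alternative 1 | 4-{(2S)-6-[4-(5,7-dimethoxy-4-oxo-4H-chromen-2-yl)phenoxy]-5,7-dimethoxy-4-oxochroman-2-yl}phenyl acetate | COc1cc(OC)c2c(=O)cc(-c3ccc(Oc4c(OC)cc5c(c4OC)C(=O)C[C@@H](c4ccc(OC(C)=O)cc4)O5)cc3)oc2c1
A3 | alternative 2 | tert-butyl 3-[4-(benzyloxy)phenyl]-2-{3-[4-(5,7-dimethoxy-4-oxo-4H-chromen-2-yl)phenoxy]-6-hydroxy-2,4-dimethoxybenzoyl}prop-2-enoate (alkene geometry not defined) | COc1cc(OC)c2c(=O)cc(-c3ccc(Oc4c(OC)cc(O)c(C(=O)C(=Cc5ccc(OCc6ccccc6)cc5)C(=O)OC(C)(C)C)c4OC)cc3)oc2c1
A4 | alternative 2 | tert-butyl (2S,3R)-2-[4-(benzyloxy)phenyl]-6-[4-(5,7-dimethoxy-4-oxo-4H-chromen-2-yl)phenoxy]-5,7-dimethoxy-4-oxochroman-3-carboxylate (2,3-trans) | COc1cc(OC)c2c(=O)cc(-c3ccc(Oc4c(OC)cc5c(c4OC)C(=O)[C@H](C(=O)OC(C)(C)C)[C@@H](c4ccc(OCc6ccccc6)cc4)O5)cc3)oc2c1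
A5 | alternative 3 | 2-[4-({1,3-dimethoxy-1-[(trimethylsilyl)oxy]buta-1,3-dien-2-yl}oxy)phenyl]-5,7-dimethoxy-4H-chromen-4-one (enol ether geometry not defined) | C=C(OC)C(Oc1ccc(-c2cc(=O)c3c(OC)cc(OC)cc3o2)cc1)=C(OC)O[Si](C)(C)C
A6 | alternative 3 | (2S)-2-[4-(benzyloxy)phenyl]-5-bromo-2,3-dihydro-4H-pyran-4-one | O=C1C[C@@H](c2ccc(OCc3ccccc3)cc2)OC=C1Br
A7 | alternative 3 | (2S)-2-[4-(benzyloxy)phenyl]-6-[4-(5,7-dimethoxy-4-oxo-4H-chromen-2-yl)phenoxy]-5-hydroxy-7-methoxychroman-4-one | COc1cc(OC)c2c(=O)cc(-c3ccc(Oc4c(OC)cc5c(c4O)C(=O)C[C@@H](c4ccc(OCc6ccccc6)cc4)O5)cc3)oc2c1
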